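## Retrosynthetic overview

1. Target 20 comes from 18 by one hydrogenation (alkene saturated, both benzyl groups removed) followed by mild acetal hydrolysis.
2. 18 comes from bis-acetal 15 and methallylsilane 16: the benzylic C–C bond and the (R) C–OMe centre are set together by an organocatalytic, enantioselective and site-selective Hosomi–Sakurai reaction on the ring A acetal.
3. 15 comes from dialdehyde 14, which is made by SNAr of fluoro aldehyde-ester 7 (ring A) with phenol 13 (ring B); this forms the diaryl ether.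
4. 7 comes from 4-fluoro-2-methoxybenzaldehyde by acetal protection and ortho-lithiation/benzyloxycarbonylation. 13 comes from 2-hydroxy-3-methoxy-5-methylbenzaldehyde by demethylation and 3-O-selective benzylation.
5. No ring is built: rings A and B are bought as benzenes and joined in the SNAr step.

Assumption: the (S,S) antipode of the IDPi catalyst is taken to give the (R) ether; if a test run on model acetal 3 shows the opposite sense, the (R,R) catalyst is used. The stereocentre is (R) by CIP (OMe > aryl > CH2 > H).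

IDPi here means a BINOL-derived imidodiphosphorimidate Brønsted acid (two 3,3'-diaryl-BINOL phosphorus units, N–SO2CF3 groups), a metal-free catalyst.

## Route

Step 1
Reactants: 1 4-fluoro-2-methoxybenzaldehyde; 2 trimethyl orthoformate
Product: 3 1-(dimethoxymethyl)-4-fluoro-2-methoxybenzene
Conditions: HC(OMe)3 (3 equiv), p-TsOH·H2O (1 mol%), MeOH, rt; K2CO3 quench
Reagents that add atoms: trimethyl orthoformate (2), COC(OC)OC; methanol, CO
Why: Acid-catalysed acetalisation driven by the orthoformate as water scavenger; the acetal masks the aldehyde against the lithium amide of step 2.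

Step 2
Reactants: 3 1-(dimethoxymethyl)-4-fluoro-2-methoxybenzene; 4 benzyl chloroformate
Product: 7 benzyl 6-fluoro-3-formyl-2-methoxybenzoate, via aryllithium 5 (not isolated), via acetal ester 6 (not isolated)
Conditions: LiN(i-Pr)2 (1.15 equiv), THF, −78 °C, 1 h; CbzCl (1.3 equiv), −78 to 0 °C; then 1 M HCl, THF, rt
Reagents that add atoms: benzyl chloroformate (4), O=C(Cl)OCc1ccccc1; water, O
Why: Directed ortho-metalation removes the most acidic C–H, flanked by F and OMe, at −78 °C (below the temperature of LiF loss to an aryne), acylation of aryllithium 5 by the chloroformate gives the doubly ortho-substituted ester 6 that resists a second addition, and dilute acid hydrolyses the acetal to the aldehyde.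

Step 3
Reactants: 8 2-hydroxy-3-methoxy-5-methylbenzaldehyde
Product: 10 2,3-dihydroxy-5-methylbenzaldehyde, via cyclic bromoborane 9 (not isolated)
Conditions: BBr3 (2.2 equiv), CH2Cl2, −78 °C to rt; then H2O, 0 °C
Reagents that add atoms: none
Why: Lewis acid aryl methyl ether cleavage, in which BBr3 binds the phenol/methoxy pair and bromide removes the methyl group by SN2 to give cyclic bromoborane 9, which water hydrolyses while the aldehyde is untouched.

Step 4
Reactants: 10 2,3-dihydroxy-5-methylbenzaldehyde; 11 benzyl bromide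
Product: 13 3-(benzyloxy)-2-hydroxy-5-methylbenzaldehyde, via disodium dianion 12 (not isolated)
Conditions: NaH (2.2 equiv), DMSO, rt, 1 h; BnBr (1.0 equiv), rt; 1 M HCl work-up
Reagents that add atoms: benzyl bromide (11), BrCc1ccccc1
Why: Regioselective Williamson etherification of dianion 12, in which the 2-oxide is delocalised into the ortho formyl group and chelated to sodium, so the single equivalent of BnBr alkylates the more basic 3-oxide.

Step 5
Reactants: 7 benzyl 6-fluoro-3-formyl-2-methoxybenzoate; 13 3-(benzyloxy)-2-hydroxy-5-methylbenzaldehyde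
Product: 14 benzyl 6-[2-(benzyloxy)-6-formyl-4-methylphenoxy]-3-formyl-2-methoxybenzoate
Conditions: K2CO3 (1.5 equiv), DMF, 60 °C
Reagents that add atoms: none
Why: SNAr (addition–elimination via a Meisenheimer intermediate) in which the fluoride, para to the formyl group and ortho to the ester, is displaced by the phenoxide of 13, whose only free oxygen is the one ortho to the ring B formyl group.

Step 6
Reactants: 14 benzyl 6-[2-(benzyloxy)-6-formyl-4-methylphenoxy]-3-formyl-2-methoxybenzoate; 2 trimethyl orthoformate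
Product: 15 benzyl 6-[2-(benzyloxy)-6-(dimethoxymethyl)-4-methylphenoxy]-3-(dimethoxymethyl)-2-methoxybenzoate
Conditions: HC(OMe)3 (6 equiv), p-TsOH·H2O (2 mol%), MeOH–CH2Cl2, rt; Et3N quench
Reagents that add atoms: trimethyl orthoformate (2), COC(OC)OC; methanol, CO
Why: Acid-catalysed acetalisation of both aldehydes, which turns the ring A aldehyde into the oxocarbenium precursor for step 7 and masks the ring B aldehyde for steps 7 and 8, while the hindered benzyl ester does not transesterify at rt.

Step 7
Reactants: 15 benzyl 6-[2-(benzyloxy)-6-(dimethoxymethyl)-4-methylphenoxy]-3-(dimethoxymethyl)-2-methoxybenzoate; 16 (2-methylallyl)trimethylsilane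
Product: 18 benzyl 6-[2-(benzyloxy)-6-(dimethoxymethyl)-4-methylphenoxy]-2-methoxy-3-[(1R)-1-methoxy-3-methylbut-3-en-1-yl]benzoate, via methoxycarbenium ion 17 (not isolated)
Conditions: 16 (1.2 equiv), (S,S)-IDPi (3 mol%), toluene, −78 to −60 °C; Et3N quench; Et3N-deactivated silica
Reagents that add atoms: (2-methylallyl)trimethylsilane (16), C=C(C)C[Si](C)(C)C
Why: Proposed new method: an enantioselective and site-selective Hosomi–Sakurai methallylation of an aryl dimethyl acetal under silylium asymmetric counteranion-directed catalysis, in which the IDPi acid is silylated by 16 (isobutene lost), the Me3Si–IDPi species abstracts one methoxy group of the ring A acetal as MeOSiMe3 to give methoxycarbenium ion 17 (ionisation is much easier on ring A, whose cation has ortho-OMe and para-aryloxy donors, than on ring B, whose cation has one weakly donating and bulky ortho-aryloxy group), 17 is held as a contact ion pair in the confined chiral anion, 16 adds to one enantioface to set the (R) centre directly as the methyl ether, and loss of Me3Si+ returns the catalyst; the closest known reaction types are the IDPi-catalysed Hosomi–Sakurai allylation of aldehydes (which gives silyl ethers) and chiral-anion or hydrogen-bond-donor controlled Mukaiyama-type additions to aryl methoxycarbenium ions from dimethyl acetals, whereas allylsilane addition to an acyclic acetal with enantiocontrol and with discrimination between two acetals in one molecule has not been shown.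

Step 8
Reactants: 18 benzyl 6-[2-(benzyloxy)-6-(dimethoxymethyl)-4-methylphenoxy]-2-methoxy-3-[(1R)-1-methoxy-3-methylbut-3-en-1-yl]benzoate
Product: 20 6-(2-formyl-6-hydroxy-4-methylphenoxy)-2-methoxy-3-[(1R)-1-methoxy-3-methylbutyl]benzoic acid, via acetal acid 19 (not isolated)
Conditions: H2 (1 atm), 10% Pd/C, EtOAc, rt; filter; then 0.5 M HCl, THF–H2O, 0 °C to rt, 15 min
Reagents that add atoms: water, O
Why: Heterogeneous hydrogenation and hydrogenolysis saturate the 1,1-disubstituted alkene and cleave the benzyl ester and aryl benzyl ether while the ring B aldehyde is masked as its acetal and the secondary benzylic methyl ether is left alone in neutral EtOAc, and brief dilute acid then hydrolyses the acetal far faster than it can ionise the benzylic ether, so the (R) centre is kept and 20 is the target.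

## Compound list

1 | 4-fluoro-2-methoxybenzaldehyde | COc1cc(F)ccc1C=O | starting material
2 | trimethyl orthoformate | COC(OC)OC | starting material
3 | 1-(dimethoxymethyl)-4-fluoro-2-methoxybenzene | COc1cc(F)ccc1C(OC)OC | intermediate
4 | benzyl chloroformate | O=C(Cl)OCc1ccccc1 | starting material
5 | [3-(dimethoxymethyl)-6-fluoro-2-methoxyphenyl]lithium | COc1c([Li])c(F)ccc1C(OC)OC | intermediate
6 | benzyl 3-(dimethoxymethyl)-6-fluoro-2-methoxybenzoate | COc1c(C(=O)OCc2ccccc2)c(F)ccc1C(OC)OC | intermediate
7 | benzyl 6-fluoro-3-formyl-2-methoxybenzoate | COc1c(C(=O)OCc2ccccc2)c(F)ccc1C=O | intermediate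
8 | 2-hydroxy-3-methoxy-5-methylbenzaldehyde | COc1cc(C)cc(C=O)c1O | starting material
9 | 2-bromo-6-methyl-1,3,2-benzodioxaborole-4-carbaldehyde | O=Cc1cc(C)cc2OB(Br)Oc12 | intermediate
10 | 2,3-dihydroxy-5-methylbenzaldehyde | O=Cc1cc(C)cc(O)c1O | intermediate
11 | benzyl bromide | BrCc1ccccc1 | starting material
12 | disodium 3-formyl-5-methylbenzene-1,2-bis(olate) | [Na+].[Na+].[O-]c1cc(C)cc(C=O)c1[O-] | intermediate
13 | 3-(benzyloxy)-2-hydroxy-5-methylbenzaldehyde | O=Cc1cc(C)cc(OCc2ccccc2)c1O | intermediate
14 | benzyl 6-[2-(benzyloxy)-6-formyl-4-methylphenoxy]-3-formyl-2-methoxybenzoate | COc1c(C=O)ccc(Oc2c(OCc3ccccc3)cc(C)cc2C=O)c1C(=O)OCc1ccccc1 | intermediate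
15 | benzyl 6-[2-(benzyloxy)-6-(dimethoxymethyl)-4-methylphenoxy]-3-(dimethoxymethyl)-2-methoxybenzoate | COc1c(C(OC)OC)ccc(Oc2c(OCc3ccccc3)cc(C)cc2C(OC)OC)c1C(=O)OCc1ccccc1 | intermediate
16 | (2-methylallyl)trimethylsilane | C=C(C)C[Si](C)(C)C | starting material
17 | ring A methoxycarbenium ion of 15 (cation of the ion pair with the IDPi anion) | COc1c(C=[O+]C)ccc(Oc2c(OCc3ccccc3)cc(C)cc2C(OC)OC)c1C(=O)OCc1ccccc1 | intermediate
18 | benzyl 6-[2-(benzyloxy)-6-(dimethoxymethyl)-4-methylphenoxy]-2-methoxy-3-[(1R)-1-methoxy-3-methylbut-3-en-1-yl]benzoate | COc1c([C@@H](CC(C)=C)OC)ccc(Oc2c(OCc3ccccc3)cc(C)cc2C(OC)OC)c1C(=O)OCc1ccccc1 | intermediate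
19 | 6-[2-(dimethoxymethyl)-6-hydroxy-4-methylphenoxy]-2-methoxy-3-[(1R)-1-methoxy-3-methylbutyl]benzoic acid | COc1c([C@@H](CC(C)C)OC)ccc(Oc2c(O)cc(C)cc2C(OC)OC)c1C(=O)O | intermediate
20 | 6-(2-formyl-6-hydroxy-4-methylphenoxy)-2-methoxy-3-[(1R)-1-methoxy-3-methylbutyl]benzoic acid | COc1c([C@@H](CC(C)C)OC)ccc(Oc2c(O)cc(C)cc2C=O)c1C(=O)O | target

## Step count and risk

Total steps: 8. Longest linear sequence: 6 (steps 1, 2, 5, 6, 7, 8).

**Step 7 (proposed new methallylation).** It may fail on enantioselectivity with this large substrate or on discrimination between the two acetals. The fallback uses known reactions only, sets out from 7 (with 13) and comes back at 18. Phenol 13 is acetalised (HC(OMe)3, MeOH, cat. p-TsOH, then K2CO3) to 2-(benzyloxy)-6-(dimethoxymethyl)-4-methylphenol F1, used directly. SNAr of 7 with it (K2CO3, DMF, 60 °C) gives benzyl 6-[2-(benzyloxy)-6-(dimethoxymethyl)-4-methylphenoxy]-3-formyl-2-methoxybenzoate F2, in which only ring A has a free aldehyde. Chiral phosphoric acid-catalysed methallylboration (2-methylallylboronic acid pinacol ester, (R)-TRIP 5 mol%, toluene, −30 °C; the antipode if the sense is opposite) gives benzyl 6-[2-(benzyloxy)-6-(dimethoxymethyl)-4-methylphenoxy]-3-[(1R)-1-hydroxy-3-methylbut-3-en-1-yl]-2-methoxybenzoate F3. O-Methylation (NaH, MeI, THF, 0 °C) then gives 18.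

**Step 8 (global hydrogenation).** The ring B acetal or the benzylic methyl ether may be hydrogenolysed during the slow cleavage of the aryl benzyl ether. The fallback uses allyl in place of benzyl so that no hydrogenolysis is needed; it sets out from 3 (and 10) and comes back at 19.
- 3 is lithiated as in step 2 and trapped with allyl chloroformate, then dilute acid, to give prop-2-en-1-yl 6-fluoro-3-formyl-2-methoxybenzoate F4.
- 10 is alkylated as in step 4 with allyl bromide to give 2-hydroxy-5-methyl-3-(prop-2-en-1-yloxy)benzaldehyde F5.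
- SNAr as in step 5 gives prop-2-en-1-yl 3-formyl-6-[2-formyl-4-methyl-6-(prop-2-en-1-yloxy)phenoxy]-2-methoxybenzoate F6.
- Acetalisation as in step 6 gives prop-2-en-1-yl 3-(dimethoxymethyl)-6-[2-(dimethoxymethyl)-4-methyl-6-(prop-2-en-1-yloxy)phenoxy]-2-methoxybenzoate F7.
- Methallylation as in step 7 gives prop-2-en-1-yl 6-[2-(dimethoxymethyl)-4-methyl-6-(prop-2-en-1-yloxy)phenoxy]-2-methoxy-3-[(1R)-1-methoxy-3-methylbut-3-en-1-yl]benzoate F8.
- Pd(PPh3)4 (5 mol%), morpholine, THF, rt with a pH 5 work-up removes both allyl groups to give 6-[2-(dimethoxymethyl)-6-hydroxy-4-methylphenoxy]-2-methoxy-3-[(1R)-1-methoxy-3-methylbut-3-en-1-yl]benzoic acid F9.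
- Diimide (2-nitrobenzenesulfonyl hydrazide, Et3N, CH2Cl2, rt) saturates the alkene to give 19, which is hydrolysed to 20 as in step 8.

**Step 4 (regioselective benzylation).** It may give mixtures of 2-O, 3-O and dibenzyl products. The fallback sets out from 10 and comes back at 13. Both oxygens are benzylated (BnBr 2.5 equiv, K2CO3, DMF, 60 °C) to 2,3-bis(benzyloxy)-5-methylbenzaldehyde F10. The benzyl ether ortho to the formyl group is then removed selectively by chelation-controlled cleavage with MgBr2·OEt2 (toluene–Et2O, reflux) to give 13.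

## Further compounds

F1 | step 7 | 2-(benzyloxy)-6-(dimethoxymethyl)-4-methylphenol | COC(OC)c1cc(C)cc(OCc2ccccc2)c1O
F2 | step 7 | benzyl 6-[2-(benzyloxy)-6-(dimethoxymethyl)-4-methylphenoxy]-3-formyl-2-methoxybenzoate | COc1c(C=O)ccc(Oc2c(OCc3ccccc3)cc(C)cc2C(OC)OC)c1C(=O)OCc1ccccc1
F3 | step 7 | benzyl 6-[2-(benzyloxy)-6-(dimethoxymethyl)-4-methylphenoxy]-3-[(1R)-1-hydroxy-3-methylbut-3-en-1-yl]-2-methoxybenzoate | COc1c([C@@H](CC(C)=C)O)ccc(Oc2c(OCc3ccccc3)cc(C)cc2C(OC)OC)c1C(=O)OCc1ccccc1
F4 | step 8 | prop-2-en-1-yl 6-fluoro-3-formyl-2-methoxybenzoate | COc1c(C(=O)OCC=C)c(F)ccc1C=O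
F5 | step 8 | 2-hydroxy-5-methyl-3-(prop-2-en-1-yloxy)benzaldehyde | O=Cc1cc(C)cc(OCC=C)c1O
F6 | step 8 | prop-2-en-1-yl 3-formyl-6-[2-formyl-4-methyl-6-(prop-2-en-1-yloxy)phenoxy]-2-methoxybenzoate | COc1c(C=O)ccc(Oc2c(OCC=C)cc(C)cc2C=O)c1C(=O)OCC=C
F7 | step 8 | prop-2-en-1-yl 3-(dimethoxymethyl)-6-[2-(dimethoxymethyl)-4-methyl-6-(prop-2-en-1-yloxy)phenoxy]-2-methoxybenzoate | COc1c(C(OC)OC)ccc(Oc2c(OCC=C)cc(C)cc2C(OC)OC)c1C(=O)OCC=C
F8 | step 8 | prop-2-en-1-yl 6-[2-(dimethoxymethyl)-4-methyl-6-(prop-2-en-1-yloxy)phenoxy]-2-methoxy-3-[(1R)-1-methoxy-3-methylbut-3-en-1-yl]benzoate | COc1c([C@@H](CC(C)=C)OC)ccc(Oc2c(OCC=C)cc(C)cc2C(OC)OC)c1C(=O)OCC=C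
F9 | step 8 | 6-[2-(dimethoxymethyl)-6-hydroxy-4-methylphenoxy]-2-methoxy-3-[(1R)-1-methoxy-3-methylbut-3-en-1-yl]benzoic acid | COc1c([C@@H](CC(C)=C)OC)ccc(Oc2c(O)cc(C)cc2C(OC)OC)c1C(=O)O
F10 | step 4 | 2,3-bis(benzyloxy)-5-methylbenzaldehyde | O=Cc1cc(C)cc(OCc2ccccc2)c1OCc1ccccc1
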